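## The problem

The target 17 is a 3',8''-linked biflavone. A 7,4'-dimethoxyflavone (benzo ring A, pyranone ring C, aryl ring B; unprimed and single-primed atoms) is bonded through C3' of ring B to C8'' of a 7'',4'''-dihydroxyflavone (benzo ring D, pyranone ring F, aryl ring E; double- and triple-primed atoms). There is no stereocentre. The only stereochemical element is the C3'–C8'' axis, which the structure leaves undefined, so nothing has to be controlled and nothing is available as a control element. The difficult region is ring D: C8'' carries the biaryl bond and lies between two oxygen-bearing carbons, C7'' and C8a''. The biaryl bond is therefore tri-ortho-substituted, and a resorcinol-type precursor would need its two oxygens told apart. The four oxygen substituents form two sets that must stay distinct: two methyl ethers on flavone 1 and two free phenols on flavone 2. The phenols therefore need a mask that can be removed without touching aryl methyl ethers. Both pyranones are vinylogous esters: hard nucleophiles can add at C2 or C2'' and open the ring, and the C2=C3 bonds can be reduced, so the late steps must be mild on both counts. The enabling feature is that C8a'' (ortho) and C7'' (para) are both conjugated with C4a'', the carbon that bears the C4'' carbonyl. Each oxygen can therefore enter as a fluoride that is displaced in a carbonyl-activated SNAr reaction, and geometry separates the two sites, because only the ortho fluoride can be reached from within the molecule.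

## Retrosynthesis

**17 from 16.** The two O–benzyl bonds are cut last, which leads back to the dibenzyl ether 16. Benzyl is preferred to a second pair of methyl ethers or to silyl groups: hydrogenolysis leaves the aryl methyl ethers alone, both groups fall in one operation, and a benzyl ether survives the basic steps that precede it. The forward reaction must cleave two benzyl ethers without saturating either C2=C3 bond.

**16 from 15.** The C7''–O bond is cut next, so that the C7'' oxygen becomes the fluoride of 15. This fluorine is para to C4a'' and is activated by the C4'' carbonyl once ring F exists. Until then it is an inert placeholder that needs no protection and no differentiation from its neighbour. The forward step asks a benzyl alkoxide to displace a fluoride flanked by the biaryl bond faster than it damages either pyranone.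

**15 from 13.** The key cut is the O1''–C8a'' bond of ring F, which opens 15 to the 1,3-diketone 13 (reacting as its enolate 14). The classical alternative, cutting O1''–C2'' and closing an ortho-hydroxyaryl diketone by dehydration, would require a free phenol at C8a'' beside a protected oxygen at C7'' on a 2-aryl resorcinol. The aryl C–O cut removes that need: both oxygens are fluorides, and the ring closure itself decides which one reacts. The precursor loses a ring and gains only a flexible diketone chain.

**13 from 11 and 12.** The C2''–C3'' bond is cut, giving the methyl ketone 11 and 4-(benzyloxy)benzoyl chloride 12. This direction is preferred to the reverse one (a difluorobiaryl acid chloride plus an acetophenone enolate), because the acetyl group of 11 arrives in one step on the small ring D piece and 12 is a stock reagent. The forward acylation must enolise the methyl ketone without strong base or free alkoxide, since both fluorides are already carbonyl-activated and flavone 1 is present.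

**11 from 10 and 6.** The C3'–C8'' biaryl bond is cut into the bromide 10 and the boronate 6. Boron is placed on ring B because 2,6-difluorophenylboron species protodeboronate readily, while the di-ortho-fluoro bromide is small and electron-poor and should undergo oxidative addition easily. The coupling precedes the diketone, which would otherwise chelate palladium. This cut divides the molecule into flavone 1 and an eight-carbon ring D unit.

**10 from 7.** The aryl–acetyl bond (the future C4a''–C4'') is cut, leading to 2-bromo-1,3-difluorobenzene 7 through the aryllithium 8 and the adduct 9. Compound 7 is symmetric: its two hydrogens ortho to fluorine are equivalent, so one regioisomer results, and bromine already marks the future C8''. The forward step needs deprotonation without bromine–lithium exchange, which means an amide base at low temperature.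

**6 from 5, 3, 1 and 2.** The C–B bond of 6 goes back to the bromide 5. The O1–C2 bond of 5 goes back, through the flavanone 4, to the chalcone 3, and its enone C=C bond goes back to the acetophenone 1 and the aldehyde 2. Both methyl ethers of flavone 1 are bought with 1 and 2, and the bromine of 2 marks C3' from the outset.

## Roads not taken

**Alternative 1: ring B built by a pyrone Diels–Alder reaction.**
- Cut: two bonds of ring B, C2'–C3' and C4'–C5', so the biaryl bond is inherited from an aryl–alkyne bond.
- Key step: methyl coumalate A3 reacts with the 8''-(methoxyethynyl)flavone A2 in an inverse-demand Diels–Alder addition. The bridged adduct loses CO2 to give the methyl benzoate A1.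
- Merits: the polarised partners fix the regiochemistry. The nucleophilic alkyne carbon, which bears the flavone, bonds to C6 of A3, so the ester ends up para to the methoxy group and meta to the biaryl bond, as flavone 1 requires. No hindered cross-coupling is needed.
- Weak points: A2 is an aryl ynol ether at the most crowded position of a complete, protected flavone 2. Its preparation needs an 8''-halide with differentiated ring D oxygens and a fragile methoxyethynyl donor. Ynol ethers hydrate and oligomerise easily, and the cycloaddition needs prolonged heating. After A1, flavone 1 still has to be built from the ester with 1 by acylation and cyclodehydration before deprotection.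
- Comparison: this road avoids the hindered Suzuki coupling and the alkoxide treatment of two pyranones, which are the soft spots of the chosen plan. In return it is longer, runs every step on the most valuable intermediate and relies on a sensitive alkyne. The chosen plan offers stable intermediates, stock building blocks and a directly precedented closure.

**Alternative 2: silicon-tethered intramolecular C–H arylation.**
- Cut: the C3'–C8'' bond, formed within a temporary ring.
- Key step: the bis(aryloxy)di-tert-butylsilane A5 links O4' of flavone 1 to O7'' of an 8''-bromoflavone 2. Pd(OAc)2-catalysed C–H arylation joins C8'' to the C–H carbon ortho to the silyloxy group and gives the seven-membered dibenzodioxasilepine A4.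
- Merits: flavone 1 needs no organometallic handle, and the tether selects the C–H bond, so the regiochemistry of the biaryl bond is as secure as in the chosen plan.
- Weak points: the unsymmetrical silylene diether must be assembled stepwise from two different phenols. Its aryl–O–Si bonds are labile to the carbonate or carboxylate base that C–H arylation needs at high temperature. Ring D again requires differentiated oxygens and a regioselective bromination. Cleaving the tether gives the diol A6 with free 4'-OH and 7''-OH, whereas the target needs 4'-OMe beside 7''-OH. Methylating the less acidic 4'-OH selectively runs against intrinsic reactivity and costs protection steps.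
- Comparison: equal in regiocontrol and elegant in the bond-forming event, but the endgame is longer and less certain. The chosen plan carries the 4'-methyl ether in from 2 and never has two phenols on different halves to distinguish.

**Alternative 3: double oxidative cyclisation of a biaryl bis-chalcone.**
- Cut: O1–C2 and O1''–C2'' together.
- Key step: iodine in hot DMSO cyclises both 2'-hydroxychalcone units of A8 and dehydrogenates them, giving A7, which is identical with compound 16 of the chosen route.
- Merits: it repeats the reaction of step 2 on two sites in one flask, is highly convergent and reaches 16 without the fluoride exchange of step 8. In step count it is at least as short as the chosen plan, and all of its reactions are classical.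
- Weak points: ring D must enter as an aryl ketone with a free hydroxyl and a benzyloxy group on either side of the coupling carbon. That requires differentiating the resorcinol oxygens and making the biaryl bond at an electron-rich, doubly oxygen-flanked halide, which is slower in oxidative addition and more crowded than the difluoro bromide 10. The two aldol condensations use a methyl ketone and an aldehyde that cannot be allowed to meet within one molecule. This fixes the order of events and forces the hindered coupling onto base-sensitive chalcones. Both oxidations must go to completion, or mixed flavanone–flavone products result.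
- Comparison: this is the strongest competitor and is better in endgame simplicity. The chosen plan sets against it an easy cross-coupling of a small, electron-poor bromide, no oxygen differentiation on ring D, and closure of flavone 2 as a single, non-oxidative event that can be optimised by itself.

Key step: step 7

Assumption: the C3'–C8'' axis is drawn without configuration and is treated as stereochemically undefined; no step is asked to control it.
Assumption: the acid chloride 12 is taken as a stock reagent.

## Route

Step 1
Reactants: 1 2-hydroxy-4-methoxyacetophenone; 2 3-bromo-4-methoxybenzaldehyde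
Product: 3 (E)-3-(3-bromo-4-methoxyphenyl)-1-(2-hydroxy-4-methoxyphenyl)prop-2-en-1-one
Conditions: KOH, EtOH, rt; then aq. HCl
Reagents that add atoms: none
Why: Claisen–Schmidt condensation: the enolate of 1 adds to the non-enolisable aldehyde 2 and the aldol loses water by an E1cB pathway to give the conjugated enone in its favoured (E) geometry; the aryl bromide and the methyl ethers are inert to ethanolic hydroxide.

Step 2
Reactants: 3 (E)-3-(3-bromo-4-methoxyphenyl)-1-(2-hydroxy-4-methoxyphenyl)prop-2-en-1-one
Product: 5 2-(3-bromo-4-methoxyphenyl)-7-methoxy-4H-chromen-4-one (3'-bromo-4',7-dimethoxyflavone), via racemic flavanone 4 (not isolated)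
Conditions: I2 (10 mol%), DMSO, 130 °C
Reagents that add atoms: none
Why: Iodine/DMSO oxidative cyclisation of a 2'-hydroxychalcone: oxa-Michael closure gives flavanone 4, α-iodination and loss of HI install the C2=C3 bond, and DMSO reoxidises HI to I2; the flavanone stereocentre disappears in the pyranone.

Step 3
Reactants: 5 2-(3-bromo-4-methoxyphenyl)-7-methoxy-4H-chromen-4-one
Product: 6 7-methoxy-2-[4-methoxy-3-(4,4,5,5-tetramethyl-1,3,2-dioxaborolan-2-yl)phenyl]-4H-chromen-4-one
Conditions: B2pin2, Pd(dppf)Cl2 (5 mol%), KOAc, 1,4-dioxane, 90 °C
Reagents that add atoms: bis(pinacolato)diboron, CC1(C)OB(B2OC(C)(C)C(C)(C)O2)OC1(C)C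
Why: Miyaura borylation: oxidative addition of the aryl bromide to zerovalent palladium, acetate-assisted transmetalation from the diboron reagent and reductive elimination; KOAc is too weak a base to couple 6 with remaining 5, and the chromone tolerates these near-neutral conditions.

Step 4
Reactants: 7 2-bromo-1,3-difluorobenzene
Product: 10 1-(3-bromo-2,4-difluorophenyl)ethanone, via aryllithium 8 (not isolated), via lithium hemiaminal adduct 9 (not isolated)
Conditions: LiN(i-Pr)2, THF, −78 °C; MeC(O)N(OMe)Me, −78 → 0 °C; then 1 M HCl
Reagents that add atoms: N-methoxy-N-methylacetamide, CC(=O)N(C)OC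
Why: Directed ortho-lithiation followed by acylation with an N-methoxy-N-methyl amide: fluorine acidifies the adjacent C–H (the two such positions of 7 are equivalent), the amide base does not exchange bromine, and the chelated adduct 9 releases ketone 10 only on acidic quench, so no tertiary alcohol forms; at −78 °C aryllithium 8 should neither lose LiF nor transfer bromine.

Step 5
Reactants: 10 1-(3-bromo-2,4-difluorophenyl)ethanone; 6 7-methoxy-2-[4-methoxy-3-(4,4,5,5-tetramethyl-1,3,2-dioxaborolan-2-yl)phenyl]-4H-chromen-4-one
Product: 11 2-[3-(3-acetyl-2,6-difluorophenyl)-4-methoxyphenyl]-7-methoxy-4H-chromen-4-one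
Conditions: Pd(OAc)2 (5 mol%), SPhos, K3PO4, toluene/H2O, 90 °C
Reagents that add atoms: none
Why: Suzuki–Miyaura coupling: the electron-poor bromide flanked by two small fluorines adds readily to zerovalent palladium, the boron sits on the anisole partner so that no 2,6-difluorophenylboron species is involved, and the bulky biarylphosphine promotes reductive elimination of the tri-ortho-substituted biaryl; phosphate is mild enough to spare the ketone-activated fluorides.

Step 6
Reactants: 11 2-[3-(3-acetyl-2,6-difluorophenyl)-4-methoxyphenyl]-7-methoxy-4H-chromen-4-one; 12 4-(benzyloxy)benzoyl chloride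
Product: 13 1-[4-(benzyloxy)phenyl]-3-{2,4-difluoro-3-[2-methoxy-5-(7-methoxy-4-oxo-4H-chromen-2-yl)phenyl]phenyl}propane-1,3-dione
Conditions: MgBr2·OEt2, i-Pr2NEt, CH2Cl2, rt; then 1 M HCl
Reagents that add atoms: none
Why: Claisen-type C-acylation under soft enolisation: coordination of MgBr2 makes the methyl ketone acidic enough for the tertiary amine, and the acid chloride acylates at carbon; no alkoxide or strong base is present, so both activated fluorides and the pyranone of flavone 1 are spared, and the more acidic diketone stays metal-bound until work-up, which suppresses a second acylation.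

Step 7
Reactants: 13 1-[4-(benzyloxy)phenyl]-3-{2,4-difluoro-3-[2-methoxy-5-(7-methoxy-4-oxo-4H-chromen-2-yl)phenyl]phenyl}propane-1,3-dione
Product: 15 2-{3-[2-(4-benzyloxyphenyl)-7-fluoro-4-oxo-4H-chromen-8-yl]-4-methoxyphenyl}-7-methoxy-4H-chromen-4-one (7''-fluoro-4'''-O-benzyl biflavone), via potassium enolate 14 (not isolated)
Conditions: K2CO3, dry DMF, 80 °C
Reagents that add atoms: none
Why: K2CO3 converts the acidic diketone into the delocalised potassium enolate 14, whose oxygen on the carbon bearing the 4-benzyloxyphenyl group adds to C8a'' to give a Meisenheimer adduct; its charge is relayed through C4a'' into the C4'' carbonyl, and loss of fluoride restores ring D and completes pyranone ring F with the new O1''–C8a'' bond. The closest known reaction type is the base-mediated cyclisation of 1-(2-fluorophenyl)-1,3-diketones to flavones by intramolecular SNAr, of which this is a direct application. The ring closes in a six-membered mode onto a trigonal aromatic carbon (6-endo-trig when counted on the C8a''=C4a'' bond that carries the charge), with oxygen and carbon held 1,6 by the Z-enolate, so no strain is incurred. No stereocentre is formed. The step needs selectivity between two carbonyl-activated fluorides and oxygen- over carbon-attack: only the fluoride on C8a'' lies within reach of the enolate oxygen, the fluoride on C7'' could be displaced only intermolecularly, and attack through C3'' would require a four-membered ring. Fluoride is the best leaving group for this addition-limited substitution, so a weak base at 80 °C should suffice and should leave flavone 1, the benzyl ether and the remaining fluoride untouched. Dry DMF and moderate dilution keep external nucleophiles away from the para fluoride.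

Step 8
Reactants: 15 7''-fluoro-4'''-O-benzyl biflavone
Product: 16 2-{3-[7-benzyloxy-2-(4-benzyloxyphenyl)-4-oxo-4H-chromen-8-yl]-4-methoxyphenyl}-7-methoxy-4H-chromen-4-one (7'',4'''-di-O-benzyl biflavone)
Conditions: BnOH, NaH, THF, 0 °C; then 15, DMSO, 50 °C
Reagents that add atoms: benzyl alcohol, OCc1ccccc1
Why: Intermolecular SNAr: the fluoride on C7'' is para to C4a'', so the Meisenheimer adduct of benzyloxide is stabilised by the C4'' carbonyl and fluoride leaves; the methoxy groups are far poorer leaving groups, and addition of alkoxide at C2 or C2'' is reversible at this temperature.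

Step 9
Reactants: 16 7'',4'''-di-O-benzyl biflavone
Product: 17 2-{3-[7-hydroxy-2-(4-hydroxyphenyl)-4-oxo-4H-chromen-8-yl]-4-methoxyphenyl}-7-methoxy-4H-chromen-4-one (target)
Conditions: H2 (1 atm), Pd/C, THF/MeOH, rt
Reagents that add atoms: none
Why: Catalytic hydrogenolysis of both benzyl aryl ethers; aryl methyl ethers are inert, and the C2=C3 bonds, being vinylogous esters, should resist reduction at atmospheric pressure if the reaction is stopped once the benzyl groups are gone.

## Compound list

1 | 2-hydroxy-4-methoxyacetophenone | CC(=O)c1ccc(OC)cc1O | starting material
2 | 3-bromo-4-methoxybenzaldehyde | COc1ccc(C=O)cc1Br | starting material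
3 | (E)-3-(3-bromo-4-methoxyphenyl)-1-(2-hydroxy-4-methoxyphenyl)prop-2-en-1-one | COc1ccc(C(=O)/C=C/c2ccc(OC)c(Br)c2)c(O)c1 | intermediate
4 | racemic 2-(3-bromo-4-methoxyphenyl)-7-methoxychroman-4-one (not isolated) | COc1ccc2c(c1)OC(CC2=O)c1ccc(OC)c(Br)c1 | intermediate
5 | 2-(3-bromo-4-methoxyphenyl)-7-methoxy-4H-chromen-4-one | COc1ccc2c(=O)cc(-c3ccc(OC)c(Br)c3)oc2c1 | intermediate
6 | 7-methoxy-2-[4-methoxy-3-(4,4,5,5-tetramethyl-1,3,2-dioxaborolan-2-yl)phenyl]-4H-chromen-4-one | COc1ccc2c(=O)cc(-c3ccc(OC)c(B4OC(C)(C)C(C)(C)O4)c3)oc2c1 | intermediate
7 | 2-bromo-1,3-difluorobenzene | Fc1cccc(F)c1Br | starting material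
8 | (3-bromo-2,4-difluorophenyl)lithium (not isolated) | [Li]c1ccc(F)c(Br)c1F | intermediate
9 | racemic lithium 1-(3-bromo-2,4-difluorophenyl)-1-[methoxy(methyl)amino]ethanolate (not isolated) | CC(O[Li])(N(C)OC)c1ccc(F)c(Br)c1F | intermediate
10 | 1-(3-bromo-2,4-difluorophenyl)ethanone | CC(=O)c1ccc(F)c(Br)c1F | intermediate
11 | 2-[3-(3-acetyl-2,6-difluorophenyl)-4-methoxyphenyl]-7-methoxy-4H-chromen-4-one | COc1ccc2c(=O)cc(-c3ccc(OC)c(-c4c(F)ccc(C(C)=O)c4F)c3)oc2c1 | intermediate
12 | 4-(benzyloxy)benzoyl chloride | O=C(Cl)c1ccc(OCc2ccccc2)cc1 | starting material
13 | 1-[4-(benzyloxy)phenyl]-3-{2,4-difluoro-3-[2-methoxy-5-(7-methoxy-4-oxo-4H-chromen-2-yl)phenyl]phenyl}propane-1,3-dione | COc1ccc2c(=O)cc(-c3ccc(OC)c(-c4c(F)ccc(C(=O)CC(=O)c5ccc(OCc6ccccc6)cc5)c4F)c3)oc2c1 | intermediate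
14 | potassium (Z)-enolate of 13, oxygen on the carbon bearing the 4-benzyloxyphenyl group (not isolated) | COc1ccc2c(=O)cc(-c3ccc(OC)c(-c4c(F)ccc(C(=O)/C=C(\[O-])c5ccc(OCc6ccccc6)cc5)c4F)c3)oc2c1.[K+] | intermediate
15 | 2-{3-[2-(4-benzyloxyphenyl)-7-fluoro-4-oxo-4H-chromen-8-yl]-4-methoxyphenyl}-7-methoxy-4H-chromen-4-one | COc1ccc2c(=O)cc(-c3ccc(OC)c(-c4c(F)ccc5c(=O)cc(-c6ccc(OCc7ccccc7)cc6)oc45)c3)oc2c1 | intermediate
16 | 2-{3-[7-benzyloxy-2-(4-benzyloxyphenyl)-4-oxo-4H-chromen-8-yl]-4-methoxyphenyl}-7-methoxy-4H-chromen-4-one | COc1ccc2c(=O)cc(-c3ccc(OC)c(-c4c(OCc5ccccc5)ccc5c(=O)cc(-c6ccc(OCc7ccccc7)cc6)oc45)c3)oc2c1 | intermediate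
17 | 2-{3-[7-hydroxy-2-(4-hydroxyphenyl)-4-oxo-4H-chromen-8-yl]-4-methoxyphenyl}-7-methoxy-4H-chromen-4-one | COc1ccc2c(=O)cc(-c3ccc(OC)c(-c4c(O)ccc5c(=O)cc(-c6ccc(O)cc6)oc45)c3)oc2c1 | target

## Step count and risks

Total steps: 9. Longest linear sequence: 8 steps (steps 1, 2, 3, 5, 6, 7, 8, 9); step 4 supplies the ring D branch.

**Step 7 (key step).** The twisted biaryl next to C8a'' may slow the closure. Intermolecular substitution of the para fluoride could then compete, by a second enolate, by hydroxide from wet carbonate or by dimethylamine from decomposing DMF, as could retro-Claisen cleavage of the diketone. The fallback changes the order of events so that the closure runs on a small, unhindered substrate of exactly the precedented type. It sets out from 10, which is acylated with 12 under the conditions of step 6 to give 1-[4-(benzyloxy)phenyl]-3-(3-bromo-2,4-difluorophenyl)propane-1,3-dione F1. This is cyclised with K2CO3 in DMF to 2-[4-(benzyloxy)phenyl]-8-bromo-7-fluoro-4H-chromen-4-one F2. Suzuki–Miyaura coupling of F2 with 6 (Pd(OAc)2, SPhos, K3PO4) then returns to the route at 15.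

**Step 8.** Displacement at a fluoride flanked by the biaryl bond may be slow. Benzyloxide would then have time to add at C2 or C2'' and open a pyranone, or to degrade the material on prolonged heating. The fallback sets out from 15 and uses a weakly basic hydroxide surrogate instead of an alkoxide: acetohydroxamic acid and K2CO3 in DMSO at 80 °C. The hydroxamate oxygen displaces the fluoride and a Lossen-type fragmentation releases the phenoxide, giving 2-{3-[2-(4-benzyloxyphenyl)-7-hydroxy-4-oxo-4H-chromen-8-yl]-4-methoxyphenyl}-7-methoxy-4H-chromen-4-one F3. Hydrogenolysis of its single benzyl ether (H2, Pd/C) returns to the route at 17.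

**Step 6.** The chromone carbonyl of flavone 1 may sequester MgBr2 and leave enolisation incomplete, or the enolised ketone may be acylated at oxygen or twice. The fallback sets out from 11 and builds the diketone by aldol addition and oxidation. The kinetic lithium enolate (LiN(i-Pr)2, THF, −78 °C) adds to 4-(benzyloxy)benzaldehyde to give the racemic aldol 2-[3-(3-{3-[4-(benzyloxy)phenyl]-3-hydroxypropanoyl}-2,6-difluorophenyl)-4-methoxyphenyl]-7-methoxy-4H-chromen-4-one F4. Dess–Martin periodinane oxidises F4 and returns to the route at 13.

**Step 5.** Protodeboronation of the ortho-methoxyaryl boronate may outrun transmetalation to a crowded palladium centre, and aqueous base may attack the activated fluorides. The fallback sets out from 5 and uses a tin partner without aqueous base. Hexamethylditin with Pd(PPh3)4 in toluene gives 7-methoxy-2-[4-methoxy-3-(trimethylstannyl)phenyl]-4H-chromen-4-one F5. Stille coupling of F5 with 10 (Pd(PPh3)4, CuI, CsF, DMF) returns to the route at 11.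

**Step 4.** If the aryllithium warms, bromine may migrate between ring positions (halogen dance) or LiF may be lost to an aryne. The fallback sets out from 7 and replaces metalation by electrophilic substitution: Friedel–Crafts acetylation with acetyl chloride and AlCl3. Both fluorines direct to the same carbon (para to one, ortho to the other), so 10 is reached directly. This fallback makes no new compound (F0).

## Further compounds

F1 | step 7 | 1-[4-(benzyloxy)phenyl]-3-(3-bromo-2,4-difluorophenyl)propane-1,3-dione | O=C(CC(=O)c1ccc(OCc2ccccc2)cc1)c1ccc(F)c(Br)c1F
F2 | step 7 | 2-[4-(benzyloxy)phenyl]-8-bromo-7-fluoro-4H-chromen-4-one | O=c1cc(-c2ccc(OCc3ccccc3)cc2)oc2c(Br)c(F)ccc12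
F3 | step 8 | 2-{3-[2-(4-benzyloxyphenyl)-7-hydroxy-4-oxo-4H-chromen-8-yl]-4-methoxyphenyl}-7-methoxy-4H-chromen-4-one | COc1ccc2c(=O)cc(-c3ccc(OC)c(-c4c(O)ccc5c(=O)cc(-c6ccc(OCc7ccccc7)cc6)oc45)c3)oc2c1
F4 | step 6 | racemic 2-[3-(3-{3-[4-(benzyloxy)phenyl]-3-hydroxypropanoyl}-2,6-difluorophenyl)-4-methoxyphenyl]-7-methoxy-4H-chromen-4-one | COc1ccc2c(=O)cc(-c3ccc(OC)c(-c4c(F)ccc(C(=O)CC(O)c5ccc(OCc6ccccc6)cc5)c4F)c3)oc2c1
F5 | step 5 | 7-methoxy-2-[4-methoxy-3-(trimethylstannyl)phenyl]-4H-chromen-4-one | COc1ccc2c(=O)cc(-c3ccc(OC)c([Sn](C)(C)C)c3)oc2c1
F0 | step 4 | none | none
A1 | alternative 1 | methyl 3-{7-benzyloxy-2-(4-benzyloxyphenyl)-4-oxo-4H-chromen-8-yl}-4-methoxybenzoate | COC(=O)c1ccc(OC)c(-c2c(OCc3ccccc3)ccc3c(=O)cc(-c4ccc(OCc5ccccc5)cc4)oc23)c1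
A2 | alternative 1 | 7-benzyloxy-2-(4-benzyloxyphenyl)-8-(methoxyethynyl)-4H-chromen-4-one | COC#Cc1c(OCc2ccccc2)ccc2c(=O)cc(-c3ccc(OCc4ccccc4)cc3)oc12
A3 | alternative 1 | methyl coumalate (methyl 2-oxo-2H-pyran-5-carboxylate) | COC(=O)c1ccc(=O)oc1
A4 | alternative 2 | silicon-bridged biflavone (di-tert-butyl dibenzodioxasilepine) | COc1ccc2c(=O)cc(-c3ccc4c(c3)-c3c(ccc5c(=O)cc(-c6ccc(OCc7ccccc7)cc6)oc35)O[Si](C(C)(C)C)(C(C)(C)C)O4)oc2c1
A5 | alternative 2 | di-tert-butylsilylene diether of 4'-hydroxy-7-methoxyflavone and 8-bromo-7-hydroxy-4'-benzyloxyflavone | COc1ccc2c(=O)cc(-c3ccc(O[Si](C(C)(C)C)(C(C)(C)C)Oc4ccc5c(=O)cc(-c6ccc(OCc7ccccc7)cc6)oc5c4Br)cc3)oc2c1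
A6 | alternative 2 | 4',7''-dihydroxy-7-methoxy-4'''-O-benzyl biflavone | COc1ccc2c(=O)cc(-c3ccc(O)c(-c4c(O)ccc5c(=O)cc(-c6ccc(OCc7ccccc7)cc6)oc45)c3)oc2c1
A7 | alternative 3 | 7'',4'''-di-O-benzyl biflavone (identical with 16) | COc1ccc2c(=O)cc(-c3ccc(OC)c(-c4c(OCc5ccccc5)ccc5c(=O)cc(-c6ccc(OCc7ccccc7)cc6)oc45)c3)oc2c1
A8 | alternative 3 | (E,E)-biaryl bis(2'-hydroxychalcone) | COc1ccc(C(=O)/C=C/c2ccc(OC)c(-c3c(OCc4ccccc4)ccc(C(=O)/C=C/c4ccc(OCc5ccccc5)cc4)c3O)c2)c(O)c1
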